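## The problem

Bonannione A is a (2S)-flavanone: a chroman-4-one in which ring A is fused to the dihydropyranone ring C, with a 4-hydroxyphenyl ring B on C2, hydroxyls on C5 and C7, and a geranyl chain on C6. C2 is the only stereocentre, so nothing in the molecule can relay to it and its configuration must come from a reagent or catalyst. It is also fragile: benzylic, bound to O1 and β to the C4 ketone, it is lost by base-induced opening of ring C and by ionisation towards the para-oxygenated benzylic cation. Ring A is a phloroglucinol whose two oxygens ortho to the acyl carbon (the C5 oxygen and O1 on C8a) must be told apart, because closing ring C through the wrong one gives the 8-geranyl isomer. The geranyl diene rules out hydrogenolysis, strong Lewis acids and indiscriminate electrophiles, and under acid it can cyclise onto the neighbouring C5 or C7 hydroxyl. The free polyphenol is sensitive to air and base, so protecting groups must come off under mild, non-reductive conditions. The enabling feature is on ring A: the acyl carbon C4 sits on C4a and the ether oxygen O1 on the adjacent C8a, with C4a flanked by the C5 oxygen. That is the substitution pattern a 3-alkoxyaryne with its triple bond between C4a and C8a delivers when it inserts into the C–O bond of a carboxylic acid.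

## Retrosynthesis

Target 24 is traced back to its tris(methoxymethyl) ether 23 by cutting three O–CH2OMe bonds. Benzyl ethers are excluded because hydrogenolysis would reduce the chain, methyl ethers because their cleavage needs boron halides, and silyl ethers on ring A because fluoride is needed to make the aryne. The methoxymethyl (MOM) group also directs the lithiation that installs the chain and steers the aryne addition. The forward step needs an acid mild enough to leave the geranyl alkenes and C2 alone.

Flavanone 23 is opened at O1–C2 to the hydroxy ketone 22, and 22 comes from its silyl ether 21. Cutting O1–C2 is preferred over a conjugate-addition closure of an enone, which would have to create C2 without any control element, and over cutting O1–C8a, which requires a halide on ring A. The precursor is acyclic with C2 as a secondary (R)-carbinol. The forward Mitsunobu closure must go by clean inversion, faster than ionisation or β-elimination. Because only the C8a hydroxyl of 22 is free, only the 6-geranyl flavanone can form.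

Ketone 21 is cut at two bonds on adjacent ring carbons, C4–C4a and O–C8a, giving the ortho-silylaryl triflate 12 (through aryne 20) and the chiral acid 19. A Friedel–Crafts or Fries acylation of a geranylated phloroglucinol would cut only C4–C4a, could not distinguish C6 from C8, and would need acid. The aryne cut places both the carbon and the oxygen in one operation and splits the molecule into two fragments of similar size. The forward reaction needs regioselective addition to the unsymmetrical aryne and acyl transfer in preference to protonation.

Triflate 12 is traced through the C–Si and O–S bonds to bromophenol 8, and 8 through the C–Br bond to phenol 7. Phenol 7 is symmetric, so its two ortho positions are equivalent: one bromophenol, one silyl triflate and one aryne follow. The forward steps need bromination of the ring in the presence of two alkenes, then a bromine–lithium exchange that triggers an oxygen-to-carbon silyl shift.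

Phenol 7 comes from silyl ether 6, and 6 is cut at the aryl–CH2 bond to silyl ether 3 and geranyl bromide 4. Ether 3 comes from 3,5-bis(methoxymethoxy)phenol 2 and this from phloroglucinol 1. Direct C-geranylation of 1 would not leave the right oxygen free. Lithiation between the two MOM ethers of 3 is directed by both, while the bulky silyl ether blocks its own ortho positions and marks the oxygen that becomes O1.

Acid 19 is traced through ester 18 to hydroxy ester 17, whose C–H bond at the carbinol is cut to give keto ester 16. Ester 16 is cut at C3–C4 (flavanone numbering) to ketone 14 and dimethyl carbonate 15, and 14 comes from 4-hydroxyacetophenone 13. An asymmetric acetate aldol would reach 17 in fewer steps but needs a stoichiometric auxiliary. Hydrogenation of a β-keto ester sets the stereocentre catalytically on a simple substrate free of alkenes.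

## Roads not taken

Alternative 1: Ring A would be built last by a Danheiser benzannulation on a preformed chiral ring C, cutting C4a–C5, C5–C6 and C7–C8. Irradiation of the diazo ketone A2 would give a vinylketene by Wolff rearrangement. This would add to the siloxyalkyne A3, and four-electron ring opening followed by six-electron ring closure would give phenol A1. The merits are real. The position of the chain is fixed by construction, the C5 hydroxyl emerges free, and no aromatic substitution or lithiation is needed. The end-game is a buffered desilylation, gentler on the chain than the acid used in the chosen plan, and it avoids substitution at the benzylic carbon. The weak points lie in the substrates. A2 is a 2-aryl-2,3-dihydropyran-4-one whose C2 is β to a ketone with a vinylogous carboxylate as leaving group, so the stereocentre is exposed to ring opening during the heating the cascade needs. The diazo group must be introduced next to an enolisable pyranone. A3 carries a methylene that is both propargylic and allylic and is prone to isomerisation, and it needs several steps of its own. In end-game mildness this road is better. The chosen plan sets against it two fragments made from three cheap compounds by standard steps and a key reaction type already shown on simple acids and alkoxyarynes, whereas the benzannulation has not been shown on a diazo ketone of this heterocyclic kind.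

Alternative 2: Ring C would be assembled flat, cutting C4a–C4, C4–C3 and O1–C2. A carbonylative Sonogashira coupling of iodophenol A5 with alkyne A6, catalysed by PdCl2(PPh3)2 in diethylamine, would give flavone A4 in one step. An asymmetric reduction of the C2–C3 double bond would then lead to 23. This is the most convergent road and is shorter than the chosen one. A5 is the iodo analogue of bromophenol 8 and A6 is two steps from a commercial phenol. No stereocentre has to be carried, and the MOM groups fit. Its weakness is the last step. The enantioselective reduction of a 2-arylchromone bearing a peri alkoxy group at C5 is the least secure reaction on the whole map. Hydrogenation catalysts endanger the alkenes and the ketone, and hydride conditions that are basic endanger the flavanone just formed. A lesser concern is five-membered versus six-membered closure at the hindered iodide. In step count this road wins. The chosen plan sets against it a stereocentre fixed early by a hydrogenation of a simple keto ester and carried to C2 by a stereospecific inversion, so the enantio-determining step is not run on the most advanced material.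

Alternative 3: Ring C would be closed at O1–C8a with retention at C2. An intramolecular palladium-catalysed etherification of the bromo alcohol A8 (Pd(OAc)2, a bulky di-tert-butyl biarylphosphine, Cs2CO3) would give chroman A7. Desilylation, oxidation at C4 to 23 and deprotection would follow. Its merit is a true advantage over the chosen plan. C2 is never a reaction centre, so neither ionisation nor inversion is at issue, and with C4 at the alcohol level β-elimination is impossible. The weak points are these. The aryl bromide is very electron-rich, which slows reductive elimination and lets β-hydride elimination from the palladium alkoxide of a benzylic secondary alcohol compete. A8 needs a 1,3-diol chain with two differentiated oxygens and an irrelevant extra stereocentre at C4. Two redox and protecting-group steps are added after the closure. The chosen plan sets against the safer handling of C2 a shorter sequence in which C4 arrives at the ketone level and O1 and C4 are placed on ring A in one step. Its fallback for the ring closure borrows the alcohol oxidation level at C4 from this alternative.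

Key step: step 12

Remark on the chemistry: geranyl means (2E)-3,7-dimethylocta-2,6-dien-1-yl and MOM means methoxymethyl throughout; commercial geranyl bromide is taken to be the pure 2E isomer.

## Route

Step 1
Reactants: 1 phloroglucinol (benzene-1,3,5-triol)
Product: 2 3,5-bis(methoxymethoxy)phenol
Conditions: MOMCl (2.0 equiv), i-Pr2NEt, DMF, 0 °C → rt; chromatography
Reagents that add atoms: chloromethyl methyl ether (MOMCl), COCCl
Why: O-alkylation of the phenoxide by the α-chloro ether; the protection is statistical on the symmetric triol, and the bis-ether should be separable from mono- and tris-ethers by chromatography.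

Step 2
Reactants: 2 3,5-bis(methoxymethoxy)phenol
Product: 3 [3,5-bis(methoxymethoxy)phenoxy]triisopropylsilane
Conditions: TIPSCl, imidazole, DMF, rt
Reagents that add atoms: triisopropylsilyl chloride, CC(C)[Si](Cl)(C(C)C)C(C)C
Why: Standard silylation of a phenol; the bulky silyl ether tolerates n-BuLi, shields its own ortho positions and marks the oxygen that becomes O1.

Step 3
Reactants: 3 [3,5-bis(methoxymethoxy)phenoxy]triisopropylsilane, 4 geranyl bromide
Product: 6 [4-geranyl-3,5-bis(methoxymethoxy)phenoxy]triisopropylsilane, via 2,6-bis(methoxymethoxy)-4-(triisopropylsilyloxy)phenyllithium 5 (not isolated)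
Conditions: n-BuLi, THF, 0 °C; CuI (10 mol %), then 4, −78 °C → rt
Reagents that add atoms: none
Why: Directed ortho-metalation at the carbon between the two MOM ethers, which both coordinate the base, while the positions next to the bulky silyl ether are shielded. Copper-assisted SN2 alkylation by the primary allylic bromide should keep the E geometry.

Step 4
Reactants: 6 [4-geranyl-3,5-bis(methoxymethoxy)phenoxy]triisopropylsilane
Product: 7 4-geranyl-3,5-bis(methoxymethoxy)phenol
Conditions: TBAF, AcOH, THF, 0 °C
Reagents that add atoms: none
Why: Fluoride cleavage of an aryl silyl ether; acetals and alkenes are inert, and the acetic acid buffer keeps the electron-rich phenol from resting as its air-sensitive phenoxide.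

Step 5
Reactants: 7 4-geranyl-3,5-bis(methoxymethoxy)phenol
Product: 8 2-bromo-4-geranyl-3,5-bis(methoxymethoxy)phenol
Conditions: NBS (1.0 equiv), CH2Cl2, −78 °C, dark
Reagents that add atoms: N-bromosuccinimide, O=C1CCC(=O)N1Br
Why: Electrophilic aromatic bromination of a highly activated phenol; the para position is blocked and the two ortho positions are equivalent. At −78 °C with one equivalent, the ring should react far faster than the trisubstituted alkenes.

Step 6
Reactants: 8 2-bromo-4-geranyl-3,5-bis(methoxymethoxy)phenol
Product: 12 4-geranyl-3,5-bis(methoxymethoxy)-2-(trimethylsilyl)phenyl trifluoromethanesulfonate, via aryl trimethylsilyl ether 9 (not isolated), via 2-lithioaryl silyl ether 10 (not isolated), via lithium 2-silylphenolate 11 (not isolated)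
Conditions: HMDS, THF, 65 °C, then evaporation; n-BuLi, THF, −100 °C; Tf2O, −100 °C → rt
Reagents that add atoms: hexamethyldisilazane, C[Si](C)(C)N[Si](C)(C)C; trifluoromethanesulfonic anhydride, O=S(=O)(OS(=O)(=O)C(F)(F)F)C(F)(F)F
Why: O-silylation, bromine–lithium exchange, anionic 1,3 oxygen-to-carbon silyl shift (retro-Brook rearrangement) and O-triflation of the resulting phenolate. This is the established passage from ortho-bromophenols to ortho-silylaryl triflates, and exchange at −100 °C is faster than any deprotonation.

Step 7
Reactants: 13 4-hydroxyacetophenone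
Product: 14 1-[4-(methoxymethoxy)phenyl]ethan-1-one
Conditions: MOMCl, i-Pr2NEt, CH2Cl2, 0 °C → rt
Reagents that add atoms: chloromethyl methyl ether (MOMCl), COCCl
Why: Acetal protection of the phenol; the group withstands hydride, base and fluoride and leaves at the end with the other two.

Step 8
Reactants: 14 1-[4-(methoxymethoxy)phenyl]ethan-1-one, 15 dimethyl carbonate
Product: 16 methyl 3-[4-(methoxymethoxy)phenyl]-3-oxopropanoate
Conditions: NaH (2.5 equiv), 15 (excess), THF, 65 °C; AcOH quench
Reagents that add atoms: none
Why: Crossed Claisen condensation of the ketone enolate with the carbonate, driven by formation of the stabilised enolate of the β-keto ester.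

Step 9
Reactants: 16 methyl 3-[4-(methoxymethoxy)phenyl]-3-oxopropanoate
Product: 17 methyl (3R)-3-hydroxy-3-[4-(methoxymethoxy)phenyl]propanoate
Conditions: [RuCl(p-cymene)((S)-BINAP)]Cl (1 mol %), H2 (30 bar), MeOH, 50 °C
Reagents that add atoms: none
Why: Noyori asymmetric hydrogenation; the keto ester chelates the ruthenium hydride through both carbonyl oxygens and the (S)-BINAP ligand exposes one face of the ketone. For 3-aryl-3-oxopropanoates this ligand antipode gives the (R)-carbinol.

Step 10
Reactants: 17 methyl (3R)-3-hydroxy-3-[4-(methoxymethoxy)phenyl]propanoate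
Product: 18 methyl (3R)-3-(tert-butyldimethylsilyloxy)-3-[4-(methoxymethoxy)phenyl]propanoate
Conditions: TBSCl, imidazole, DMF, rt
Reagents that add atoms: tert-butyldimethylsilyl chloride, CC(C)(C)[Si](C)(C)Cl
Why: Standard silylation of a secondary alcohol under non-Lewis-acidic conditions that leave the aryl acetal alone; the stereocentre is not touched.

Step 11
Reactants: 18 methyl (3R)-3-(tert-butyldimethylsilyloxy)-3-[4-(methoxymethoxy)phenyl]propanoate
Product: 19 (3R)-3-(tert-butyldimethylsilyloxy)-3-[4-(methoxymethoxy)phenyl]propanoic acid
Conditions: LiOH·H2O, THF/MeOH/H2O, 0 °C → rt; 1 M HCl to pH 4 at 0 °C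
Reagents that add atoms: lithium hydroxide, [Li+].[OH-]
Why: Saponification of a methyl ester; hydroxide attack at the ester carbonyl at low temperature is faster than β-elimination of the silyloxy group, and the carbinol carbon is not involved.

Step 12
Reactants: 12 4-geranyl-3,5-bis(methoxymethoxy)-2-(trimethylsilyl)phenyl trifluoromethanesulfonate, 19 (3R)-3-(tert-butyldimethylsilyloxy)-3-[4-(methoxymethoxy)phenyl]propanoic acid
Product: 21 (3R)-3-(tert-butyldimethylsilyloxy)-1-[3-geranyl-6-hydroxy-2,4-bis(methoxymethoxy)phenyl]-3-[4-(methoxymethoxy)phenyl]propan-1-one, via 4-geranyl-3,5-bis(methoxymethoxy)benzyne 20 (not isolated)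
Conditions: 12 (1.3 equiv), CsF (4 equiv), THF, sealed tube, 125 °C
Reagents that add atoms: none
Why: Fluoride attacks the trimethylsilyl group of 12 and triflate leaves from the neighbouring carbon, giving aryne 20 with its triple bond between C4a and C8a; because phenol 7 is symmetric this is the only aryne that can form. The cesium carboxylate of 19 adds through oxygen to C8a: the C5 methoxymethoxy group polarises and distorts the triple bond so that the distal carbon C8a is the more electrophilic, and the negative charge develops at C4a next to the C–O bond that stabilises it. The C4a aryl anion then attacks the carbonyl of the aryl ester just formed through a four-membered transition state, and collapse of the tetrahedral intermediate with C–O cleavage gives the cesium phenoxide of ketone 21, an anionic Fries-type 1,3-acyl shift. The closest known reaction is the fluoride-induced insertion of arynes, 3-methoxybenzyne included, into the C–O bond of aliphatic and aromatic carboxylic acids to give ortho-hydroxyaryl ketones. No ring closes and no stereocentre is formed; the silyloxy carbon of 19 is not α to the carbonyl and cannot epimerise by enolisation, and the acid reacts as a carboxylate and the product rests as a phenoxide, both poor at the α-deprotonation that β-elimination would need. Two selectivities are required: the regiochemistry of addition, secured by the C5 oxygen and by the unhindered C8–H side, and acyl transfer in preference to protonation of the aryl anion, favoured by the hot aprotic medium in which the acid is present only as its salt. Only the C8a hydroxyl of 21 is free, which fixes the later ring closure to the 6-geranyl series.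

Step 13
Reactants: 21 (3R)-3-(tert-butyldimethylsilyloxy)-1-[3-geranyl-6-hydroxy-2,4-bis(methoxymethoxy)phenyl]-3-[4-(methoxymethoxy)phenyl]propan-1-one
Product: 22 (3R)-1-[3-geranyl-6-hydroxy-2,4-bis(methoxymethoxy)phenyl]-3-hydroxy-3-[4-(methoxymethoxy)phenyl]propan-1-one
Conditions: TBAF, AcOH (1:1), THF, 0 °C → rt
Reagents that add atoms: none
Why: Fluoride cleavage of the one alkyl silyl ether; the acetic acid buffer keeps the liberated β-hydroxy ketone from retro-aldol cleavage or β-elimination, and the aryl MOM ethers do not react with fluoride.

Step 14
Reactants: 22 (3R)-1-[3-geranyl-6-hydroxy-2,4-bis(methoxymethoxy)phenyl]-3-hydroxy-3-[4-(methoxymethoxy)phenyl]propan-1-one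
Product: 23 (2S)-6-geranyl-5,7-bis(methoxymethoxy)-2-[4-(methoxymethoxy)phenyl]chroman-4-one
Conditions: PPh3, DIAD, toluene/THF, −20 → 0 °C
Reagents that add atoms: none
Why: Intramolecular Mitsunobu etherification, known for ortho-hydroxyaryl β-hydroxy ketones; the acidic hydrogen-bonded phenol is the pronucleophile and displaces the oxyphosphonium group in a six-membered ring closure. The SN2 inversion turns the (R)-carbinol into C2 of (S) configuration, and since only the C8a oxygen is free only the 6-geranyl flavanone can form.

Step 15
Reactants: 23 (2S)-6-geranyl-5,7-bis(methoxymethoxy)-2-[4-(methoxymethoxy)phenyl]chroman-4-one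
Product: 24 bonannione A, (2S)-6-geranyl-5,7-dihydroxy-2-(4-hydroxyphenyl)chroman-4-one
Conditions: HCl (3 M aq)/MeOH, 25–40 °C, monitored closely
Reagents that add atoms: none
Why: Acid-catalysed transacetalisation of the three aryl MOM ethers to methanol, standard for prenylated and geranylated flavonoids. Dilute acid for a short time should leave the alkenes alone, and acid does not open ring C, so C2 keeps its configuration.

## Compound list

1 | phloroglucinol (benzene-1,3,5-triol) | Oc1cc(O)cc(O)c1 | starting material
2 | 3,5-bis(methoxymethoxy)phenol | COCOc1cc(O)cc(OCOC)c1 | intermediate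
3 | [3,5-bis(methoxymethoxy)phenoxy]triisopropylsilane | COCOc1cc(OCOC)cc(O[Si](C(C)C)(C(C)C)C(C)C)c1 | intermediate
4 | geranyl bromide, (2E)-1-bromo-3,7-dimethylocta-2,6-diene | CC(C)=CCC/C(C)=C/CBr | starting material
5 | 2,6-bis(methoxymethoxy)-4-(triisopropylsilyloxy)phenyllithium | [Li]c1c(OCOC)cc(O[Si](C(C)C)(C(C)C)C(C)C)cc1OCOC | intermediate
6 | [4-geranyl-3,5-bis(methoxymethoxy)phenoxy]triisopropylsilane | CC(C)=CCC/C(C)=C/Cc1c(OCOC)cc(O[Si](C(C)C)(C(C)C)C(C)C)cc1OCOC | intermediate
7 | 4-geranyl-3,5-bis(methoxymethoxy)phenol | CC(C)=CCC/C(C)=C/Cc1c(OCOC)cc(O)cc1OCOC | intermediate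
8 | 2-bromo-4-geranyl-3,5-bis(methoxymethoxy)phenol | CC(C)=CCC/C(C)=C/Cc1c(OCOC)cc(O)c(Br)c1OCOC | intermediate
9 | [2-bromo-4-geranyl-3,5-bis(methoxymethoxy)phenoxy]trimethylsilane | CC(C)=CCC/C(C)=C/Cc1c(OCOC)cc(O[Si](C)(C)C)c(Br)c1OCOC | intermediate
10 | [3-geranyl-2,4-bis(methoxymethoxy)-6-(trimethylsilyloxy)phenyl]lithium | CC(C)=CCC/C(C)=C/Cc1c(OCOC)cc(O[Si](C)(C)C)c([Li])c1OCOC | intermediate
11 | lithium 4-geranyl-3,5-bis(methoxymethoxy)-2-(trimethylsilyl)phenolate | CC(C)=CCC/C(C)=C/Cc1c(OCOC)cc([O-])c([Si](C)(C)C)c1OCOC.[Li+] | intermediate
12 | 4-geranyl-3,5-bis(methoxymethoxy)-2-(trimethylsilyl)phenyl trifluoromethanesulfonate | CC(C)=CCC/C(C)=C/Cc1c(OCOC)cc(OS(=O)(=O)C(F)(F)F)c([Si](C)(C)C)c1OCOC | intermediate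
13 | 4-hydroxyacetophenone | CC(=O)c1ccc(O)cc1 | starting material
14 | 1-[4-(methoxymethoxy)phenyl]ethan-1-one | CC(=O)c1ccc(OCOC)cc1 | intermediate
15 | dimethyl carbonate | COC(=O)OC | starting material
16 | methyl 3-[4-(methoxymethoxy)phenyl]-3-oxopropanoate | COC(=O)CC(=O)c1ccc(OCOC)cc1 | intermediate
17 | methyl (3R)-3-hydroxy-3-[4-(methoxymethoxy)phenyl]propanoate | COC(=O)C[C@H](c1ccc(OCOC)cc1)O | intermediate
18 | methyl (3R)-3-(tert-butyldimethylsilyloxy)-3-[4-(methoxymethoxy)phenyl]propanoate | COC(=O)C[C@H](c1ccc(OCOC)cc1)O[Si](C)(C)C(C)(C)C | intermediate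
19 | (3R)-3-(tert-butyldimethylsilyloxy)-3-[4-(methoxymethoxy)phenyl]propanoic acid | O=C(O)C[C@H](c1ccc(OCOC)cc1)O[Si](C)(C)C(C)(C)C | intermediate
20 | 4-geranyl-3,5-bis(methoxymethoxy)benzyne (triple bond between the future C4a and C8a) | CC(C)=CCC/C(C)=C/CC1=C(OCOC)C#CC=C1OCOC | intermediate
21 | (3R)-3-(tert-butyldimethylsilyloxy)-1-[3-geranyl-6-hydroxy-2,4-bis(methoxymethoxy)phenyl]-3-[4-(methoxymethoxy)phenyl]propan-1-one | CC(C)=CCC/C(C)=C/Cc1c(OCOC)cc(O)c(C(=O)C[C@H](c2ccc(OCOC)cc2)O[Si](C)(C)C(C)(C)C)c1OCOC | intermediate
22 | (3R)-1-[3-geranyl-6-hydroxy-2,4-bis(methoxymethoxy)phenyl]-3-hydroxy-3-[4-(methoxymethoxy)phenyl]propan-1-one | CC(C)=CCC/C(C)=C/Cc1c(OCOC)cc(O)c(C(=O)C[C@H](c2ccc(OCOC)cc2)O)c1OCOC | intermediate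
23 | (2S)-6-geranyl-5,7-bis(methoxymethoxy)-2-[4-(methoxymethoxy)phenyl]chroman-4-one | CC(C)=CCC/C(C)=C/Cc1c(OCOC)cc2c(c1OCOC)C(=O)C[C@@H](c1ccc(OCOC)cc1)O2 | intermediate
24 | bonannione A, (2S)-6-geranyl-5,7-dihydroxy-2-(4-hydroxyphenyl)chroman-4-one | CC(C)=CCC/C(C)=C/Cc1c(O)cc2c(c1O)C(=O)C[C@@H](c1ccc(O)cc1)O2 | target

## Step count and risks

Total: 15 steps. Longest linear sequence: 10 steps (steps 1–6, then 12–15); the acid branch contributes 5 steps (7–11) before the key step.

**Step 12 (key step).** The aryl anion at C4a may be protonated before it reaches the ester carbonyl, or it may take a proton from the α-methylene of the ester, so that O-arylation stops short of acyl transfer. Prolonged heating with fluoride may also remove the alkyl silyl group, after which dehydration across C2–C3 would erase the stereocentre. The fallback generates the same C4a anion without fluoride or heat. It sets out from bromophenol 8 and acid 19, which DCC and DMAP in CH2Cl2 would join to 2-bromo-4-geranyl-3,5-bis(methoxymethoxy)phenyl (3R)-3-(tert-butyldimethylsilyloxy)-3-[4-(methoxymethoxy)phenyl]propanoate F1. Treating F1 with t-BuLi (2 equiv) in THF at −100 °C would effect bromine–lithium exchange, and the ortho-lithiated aryl ester would undergo the same 1,3-acyl shift (a halogen–metal-exchange-initiated anionic Fries rearrangement). The fallback comes back to the route at 21.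

**Step 14.** The oxyphosphonium intermediate sits on a para-alkoxybenzylic carbon that is also β to a ketone. Ionisation would erode the configuration, and base-induced β-elimination across C2–C3 followed by unselective conjugate re-closure would destroy it. The fallback removes the carbonyl for the duration of the closure. It sets out from 22, which NaBH4 in MeOH at 0 °C would reduce to (3R)-1-[3-geranyl-6-hydroxy-2,4-bis(methoxymethoxy)phenyl]-3-[4-(methoxymethoxy)phenyl]propane-1,3-diol F2 (either C1 epimer). Mitsunobu closure (PPh3, DIAD) can engage only the C3 carbinol in a six-membered ring and would give (2S)-6-geranyl-5,7-bis(methoxymethoxy)-2-[4-(methoxymethoxy)phenyl]chroman-4-ol F3 (either C4 epimer). Dess–Martin periodinane buffered with NaHCO3 would oxidise F3, and the fallback comes back at 23. The ortho-hydroxybenzylic carbinol of F2 is hindered by two ortho substituents, but its activation remains the point to watch in this detour.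

**Step 15.** Under Brønsted acid the freed C5 or C7 hydroxyl may add to the proximal alkene of the chain, and the distal alkene may be hydrated or enter cation–olefin cyclisation. The fallback avoids protic acid during the cleavage. It sets out from 23, which TMSOTf and 2,2′-bipyridyl in MeCN/CH2Cl2 at 0 °C would convert, by exchange of the aryl acetals for silyl ethers, into (2S)-6-geranyl-5,7-bis(trimethylsilyloxy)-2-[4-(trimethylsilyloxy)phenyl]chroman-4-one F4. Addition of water would hydrolyse the aryl silyl ethers, and the fallback comes back at 24.

**Step 5.** The brominating agent may attack the trisubstituted alkenes or brominate the ring twice. The fallback introduces the silyl group by directed metalation, with no electrophilic halogen, and also replaces step 6. It sets out from 7, which isopropyl isocyanate and Et3N would convert into 4-geranyl-3,5-bis(methoxymethoxy)phenyl N-isopropylcarbamate F5. In one flask, TBSOTf and TMEDA would mask the N–H as 4-geranyl-3,5-bis(methoxymethoxy)phenyl N-(tert-butyldimethylsilyl)-N-isopropylcarbamate F6. Lithiation with n-BuLi/TMEDA at −78 °C ortho to the carbamate, then TMSCl, would give 4-geranyl-3,5-bis(methoxymethoxy)-2-(trimethylsilyl)phenyl N-(tert-butyldimethylsilyl)-N-isopropylcarbamate F7. Mild aqueous work-up would return the N–H in 4-geranyl-3,5-bis(methoxymethoxy)-2-(trimethylsilyl)phenyl N-isopropylcarbamate F8. Et2NH and DBU in MeCN at 40 °C would release 4-geranyl-3,5-bis(methoxymethoxy)-2-(trimethylsilyl)phenol F9, which PhNTf2 would triflate in the same flask. The fallback comes back at 12.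

## Further compounds

F1 | step 12 | 2-bromo-4-geranyl-3,5-bis(methoxymethoxy)phenyl (3R)-3-(tert-butyldimethylsilyloxy)-3-[4-(methoxymethoxy)phenyl]propanoate | CC(C)=CCC/C(C)=C/Cc1c(OCOC)cc(OC(=O)C[C@H](c2ccc(OCOC)cc2)O[Si](C)(C)C(C)(C)C)c(Br)c1OCOC
F2 | step 14 | (3R)-1-[3-geranyl-6-hydroxy-2,4-bis(methoxymethoxy)phenyl]-3-[4-(methoxymethoxy)phenyl]propane-1,3-diol (either C1 epimer) | CC(C)=CCC/C(C)=C/Cc1c(OCOC)cc(O)c(C(O)C[C@H](c2ccc(OCOC)cc2)O)c1OCOC
F3 | step 14 | (2S)-6-geranyl-5,7-bis(methoxymethoxy)-2-[4-(methoxymethoxy)phenyl]chroman-4-ol (either C4 epimer) | CC(C)=CCC/C(C)=C/Cc1c(OCOC)cc2c(c1OCOC)C(O)C[C@@H](c1ccc(OCOC)cc1)O2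
F4 | step 15 | (2S)-6-geranyl-5,7-bis(trimethylsilyloxy)-2-[4-(trimethylsilyloxy)phenyl]chroman-4-one | CC(C)=CCC/C(C)=C/Cc1c(O[Si](C)(C)C)cc2c(c1O[Si](C)(C)C)C(=O)C[C@@H](c1ccc(O[Si](C)(C)C)cc1)O2
F5 | step 5 | 4-geranyl-3,5-bis(methoxymethoxy)phenyl N-isopropylcarbamate | CC(C)=CCC/C(C)=C/Cc1c(OCOC)cc(OC(=O)NC(C)C)cc1OCOC
F6 | step 5 | 4-geranyl-3,5-bis(methoxymethoxy)phenyl N-(tert-butyldimethylsilyl)-N-isopropylcarbamate | CC(C)=CCC/C(C)=C/Cc1c(OCOC)cc(OC(=O)N(C(C)C)[Si](C)(C)C(C)(C)C)cc1OCOC
F7 | step 5 | 4-geranyl-3,5-bis(methoxymethoxy)-2-(trimethylsilyl)phenyl N-(tert-butyldimethylsilyl)-N-isopropylcarbamate | CC(C)=CCC/C(C)=C/Cc1c(OCOC)cc(OC(=O)N(C(C)C)[Si](C)(C)C(C)(C)C)c([Si](C)(C)C)c1OCOC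
F8 | step 5 | 4-geranyl-3,5-bis(methoxymethoxy)-2-(trimethylsilyl)phenyl N-isopropylcarbamate | CC(C)=CCC/C(C)=C/Cc1c(OCOC)cc(OC(=O)NC(C)C)c([Si](C)(C)C)c1OCOC
F9 | step 5 | 4-geranyl-3,5-bis(methoxymethoxy)-2-(trimethylsilyl)phenol | CC(C)=CCC/C(C)=C/Cc1c(OCOC)cc(O)c([Si](C)(C)C)c1OCOC
A1 | alternative 1 | (2S)-6-geranyl-5-hydroxy-7-(triisopropylsilyloxy)-2-[4-(triisopropylsilyloxy)phenyl]chroman-4-one | CC(C)=CCC/C(C)=C/Cc1c(O[Si](C(C)C)(C(C)C)C(C)C)cc2c(c1O)C(=O)C[C@@H](c1ccc(O[Si](C(C)C)(C(C)C)C(C)C)cc1)O2
A2 | alternative 1 | (2S)-6-(diazoacetyl)-2-[4-(triisopropylsilyloxy)phenyl]-2,3-dihydro-4H-pyran-4-one | [N-]=[N+]=CC(=O)C1=CC(=O)C[C@@H](c2ccc(O[Si](C(C)C)(C(C)C)C(C)C)cc2)O1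
A3 | alternative 1 | triisopropyl{[(4E)-5,9-dimethyldeca-4,8-dien-1-yn-1-yl]oxy}silane | CC(C)=CCC/C(C)=C/CC#CO[Si](C(C)C)(C(C)C)C(C)C
A4 | alternative 2 | 6-geranyl-5,7-bis(methoxymethoxy)-2-[4-(methoxymethoxy)phenyl]chromen-4-one | CC(C)=CCC/C(C)=C/Cc1c(OCOC)cc2oc(-c3ccc(OCOC)cc3)cc(=O)c2c1OCOC
A5 | alternative 2 | 4-geranyl-2-iodo-3,5-bis(methoxymethoxy)phenol | CC(C)=CCC/C(C)=C/Cc1c(OCOC)cc(O)c(I)c1OCOC
A6 | alternative 2 | 1-ethynyl-4-(methoxymethoxy)benzene | C#Cc1ccc(OCOC)cc1
A7 | alternative 3 | (2S)-4-(tert-butyldimethylsilyloxy)-6-geranyl-5,7-bis(methoxymethoxy)-2-[4-(methoxymethoxy)phenyl]chromane (either C4 epimer) | CC(C)=CCC/C(C)=C/Cc1c(OCOC)cc2c(c1OCOC)C(O[Si](C)(C)C(C)(C)C)C[C@@H](c1ccc(OCOC)cc1)O2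
A8 | alternative 3 | (1S)-3-[2-bromo-5-geranyl-4,6-bis(methoxymethoxy)phenyl]-3-(tert-butyldimethylsilyloxy)-1-[4-(methoxymethoxy)phenyl]propan-1-ol (either C3 epimer) | CC(C)=CCC/C(C)=C/Cc1c(OCOC)cc(Br)c(C(O[Si](C)(C)C(C)(C)C)C[C@H](O)c2ccc(OCOC)cc2)c1OCOC
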